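**Retrosynth overview**
- 12 ⇐ 11 (Si–O cleavage) ⇐ 10 (allyl to prenyl by cross-metathesis). The C8 side chain travels as allyl, so the cationic key step meets no trisubstituted alkene that could compete with styrene.
- Feature: ring C (O1–C2–C3–C4–C4a–C8a). O1, C8a, C4a and C4 are the oxygen, two ring carbons and carbonyl carbon of an ortho-oxygenated benzaldehyde whose carbonyl oxygen stays as the C4 oxygen; C2–C3 with the phenyl ring is styrene.
- Key disconnection: C3–C4 and O1–C2 of 10 ⇒ aryl silyl ether aldehyde 5 + styrene 6, a catalytic asymmetric formal [4+2] in which the silyl group moves from O1 to the C4 oxygen. C4 and C2 are both set here.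
- 5 ⇐ 4 (O-silylation) ⇐ 2 (aromatic Claisen shift to C3) ⇐ 1 (O-allylation).
- Ring order: rings A and B are bought (1 and styrene); ring C is the only ring formed (step 4).

Key step: step 4

Assumptions:
- Flavan numbering (O1, C2, C3, C4, C4a, C5–C8, C8a) is used for 9–12.
- "IDPi acid" is a confined chiral imidodiphosphorimidate Brønsted acid built from two 3,3'-diaryl-BINOL phosphorus units with N-triflyl groups; its N-silylated form is the active Lewis acid.
- Which antipode of the IDPi acid leads to 4R cannot be derived in advance; it is fixed by a first experiment, both antipodes being accessible from (R)- or (S)-BINOL.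

**Route**

Step 1
Reactants: 1 2-hydroxy-4,6-dimethoxybenzaldehyde
Product: 2 2-(allyloxy)-4,6-dimethoxybenzaldehyde
Conditions: allyl bromide, K2CO3, DMF, 50 °C
Reagents that add atoms: allyl bromide, C=CCBr
Why: Williamson ether synthesis, in which K2CO3 in a polar aprotic solvent breaks the hydrogen bond of the phenol to the aldehyde and the phenoxide displaces bromide from an unhindered allylic carbon at oxygen.

Step 2
Reactants: 2 2-(allyloxy)-4,6-dimethoxybenzaldehyde
Product: 4 3-allyl-2-hydroxy-4,6-dimethoxybenzaldehyde, via Claisen dienone 3 (not isolated)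
Conditions: PhNEt2, 190 °C, argon, sealed tube
Reagents that add atoms: none
Why: Aromatic Claisen rearrangement ([3,3]-sigmatropic shift) to C3, the only ortho carbon that carries hydrogen, followed by tautomerisation of dienone 3 to the phenol, which is held by its hydrogen bond to the aldehyde; no stereocentre remains.

Step 3
Reactants: 4 3-allyl-2-hydroxy-4,6-dimethoxybenzaldehyde
Product: 5 3-allyl-4,6-dimethoxy-2-(triethylsilyloxy)benzaldehyde
Conditions: Et3SiCl, imidazole, CH2Cl2, 0 °C to rt; non-aqueous work-up, filtration through Et3N-deactivated silica, azeotropic drying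
Reagents that add atoms: chlorotriethylsilane, CC[Si](Cl)(CC)CC
Why: Imidazole-promoted O-silylation of a phenol, where the small triethylsilyl electrophile reaches the flanked oxygen and the moisture-sensitive aryl silyl ether is isolated without contact with water or acid.

Step 4
Reactants: 5 3-allyl-4,6-dimethoxy-2-(triethylsilyloxy)benzaldehyde; 6 styrene
Product: 10 (2S,4R)-8-allyl-5,7-dimethoxy-2-phenyl-4-(triethylsilyloxy)chromane, via oxocarbenium ion 7 (not isolated), via benzylic cation 8 (not isolated), via silyloxonium ion 9 (not isolated)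
Conditions: IDPi acid (5 mol%) pre-silylated with CH2=CHCH2SiEt3 (10 mol%); styrene (10 equiv, freshly distilled), CH2Cl2 (0.05 M in 5), −40 °C; Et3N quench at −40 °C
Reagents that add atoms: none
Why: Proposed new method: the N-silylated IDPi (made from the acid and allyltriethylsilane with loss of propene, the same silyl group as in 5) passes Et3Si+ to the aldehyde oxygen to give oxocarbenium ion 7, an O-silylated ortho-quinone methide paired with the chiral anion; the CH2 terminus of styrene adds to its carbon (C3–C4, Prins-type, Markovnikov) to give benzylic cation 8, the aryl silyl ether oxygen captures C2 (O1–C2) to give silyloxonium ion 9, and 9 returns Et3Si+ to the anion, so that the silyl group ends on the C4 oxygen and the catalyst turns over. The closest known reaction types are silylium imidodiphosphorimidate catalysis of additions to aldehydes (Mukaiyama aldol, Hosomi–Sakurai allylation), catalytic asymmetric Prins reactions of styrenes, and acid-mediated formal [4+2] reactions of salicylaldehyde-derived oxocarbenium ions or ortho-quinone methides with styrenes that give 4-alkoxyflavans; capture of the cation by a silyl ether with onward transfer of the silyl group is the new element. Ring C closes by attack of O1 on the planar benzylic cation in a six-membered half-chair transition state, the second bond of an asynchronous cationic [4+2]. C4 (R) is set by the face of 7 that the counteranion leaves open to styrene (catalyst control), and C2 (S) by closure with phenyl pseudo-equatorial and the C4 silyloxy group pseudo-axial, which avoids peri strain with the 5-methoxy group and a 1,3-diaxial contact and gives the 2,4-trans product. The step needs styrene to be the only π nucleophile that reacts and the product to stay un-ionised: the side chain is allyl, a monosubstituted alkene far less nucleophilic than styrene and unable to reach the cation of its own molecule, styrene is in excess, and the cold reaction is quenched with Et3N before the catalyst can silylate the C4 oxygen of 10.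

Step 5
Reactants: 10 (2S,4R)-8-allyl-5,7-dimethoxy-2-phenyl-4-(triethylsilyloxy)chromane
Product: 11 (2S,4R)-5,7-dimethoxy-8-(3-methylbut-2-en-1-yl)-2-phenyl-4-(triethylsilyloxy)chromane
Conditions: second-generation Grubbs catalyst RuCl2(=CHPh)(PCy3)(H2IMes) (5 mol%), 2-methyl-2-butene/CH2Cl2, 35 °C
Reagents that add atoms: 2-methyl-2-butene, CC=C(C)C
Why: Olefin cross-metathesis of the only alkene in 10, a terminal allyl group, with a large excess of 2-methyl-2-butene, which delivers the isopropylidene unit while propene leaves; the silyl ether and both stereocentres are not touched.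

Step 6
Reactants: 11 (2S,4R)-5,7-dimethoxy-8-(3-methylbut-2-en-1-yl)-2-phenyl-4-(triethylsilyloxy)chromane
Product: 12 (2S,4R)-5,7-dimethoxy-8-(3-methylbut-2-en-1-yl)-2-phenylchroman-4-ol
Conditions: Bu4NF, AcOH (1:1), THF, 0 °C; chromatography on Et3N-deactivated silica
Reagents that add atoms: none
Why: Fluoride-mediated desilylation breaks the Si–O bond and leaves the C4–O bond intact, so C4 keeps its configuration, and the acetic acid buffer keeps the medium near neutral so that the electron-rich benzylic alcohol does not ionise.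

**Compound list**
1 | 2-hydroxy-4,6-dimethoxybenzaldehyde | COc1cc(O)c(C=O)c(OC)c1 | starting material
2 | 2-(allyloxy)-4,6-dimethoxybenzaldehyde | COc1cc(OCC=C)c(C=O)c(OC)c1 | intermediate
3 | Claisen dienone, 2,4-dimethoxy-6-oxo-5-(prop-2-en-1-yl)cyclohexa-1,3-diene-1-carbaldehyde (racemic, not isolated) | COC1=CC(OC)=C(C=O)C(=O)C1CC=C | intermediate
4 | 3-allyl-2-hydroxy-4,6-dimethoxybenzaldehyde | COc1cc(OC)c(C=O)c(O)c1CC=C | intermediate
5 | 3-allyl-4,6-dimethoxy-2-(triethylsilyloxy)benzaldehyde | COc1cc(OC)c(C=O)c(O[Si](CC)(CC)CC)c1CC=C | intermediate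
6 | styrene | C=Cc1ccccc1 | starting material
7 | oxocarbenium ion, 5 silylated at the aldehyde oxygen, paired with the IDPi anion (not isolated) | COc1cc(OC)c(C=[O+][Si](CC)(CC)CC)c(O[Si](CC)(CC)CC)c1CC=C | intermediate
8 | benzylic cation, (3R)-3-[3-allyl-4,6-dimethoxy-2-(triethylsilyloxy)phenyl]-1-phenyl-3-(triethylsilyloxy)propan-1-ylium (not isolated) | COc1cc(OC)c([C@H](O[Si](CC)(CC)CC)C[CH+]c2ccccc2)c(O[Si](CC)(CC)CC)c1CC=C | intermediate
9 | silyloxonium ion, 10 carrying a second triethylsilyl group on O1 (not isolated) | COc1cc(OC)c2c(c1CC=C)[O+]([Si](CC)(CC)CC)[C@H](c1ccccc1)C[C@H]2O[Si](CC)(CC)CC | intermediate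
10 | (2S,4R)-8-allyl-5,7-dimethoxy-2-phenyl-4-(triethylsilyloxy)chromane (2,4-trans) | COc1cc(OC)c2c(c1CC=C)O[C@H](c1ccccc1)C[C@H]2O[Si](CC)(CC)CC | intermediate
11 | (2S,4R)-5,7-dimethoxy-8-(3-methylbut-2-en-1-yl)-2-phenyl-4-(triethylsilyloxy)chromane | COc1cc(OC)c2c(c1CC=C(C)C)O[C@H](c1ccccc1)C[C@H]2O[Si](CC)(CC)CC | intermediate
12 | (2S,4R)-5,7-dimethoxy-8-(3-methylbut-2-en-1-yl)-2-phenylchroman-4-ol (2,4-trans) | COc1cc(OC)c2c(c1CC=C(C)C)O[C@H](c1ccccc1)C[C@H]2O | target

Total step count: 6
Longest linear sequence: 6 steps (1 to 12)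

**Steps most likely to fail**

Step 4 (proposed new method).
- What may go wrong: ion 7 is stabilised by three oxygen donors and may be attacked too slowly by styrene; styrene may oligomerise cationically; the catalyst may ionise the C4–O bond of 10, with loss of the C4 configuration or elimination; facial or trans selectivity may be poor.
- Fallback with known chemistry, from 4 back to 12:
  - Cross-metathesis of 4 with 2-methyl-2-butene (second-generation Grubbs catalyst RuCl2(=CHPh)(PCy3)(H2IMes)) should give 2-hydroxy-4,6-dimethoxy-3-(3-methylbut-2-en-1-yl)benzaldehyde F1.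
  - Excess HC≡CMgBr in THF at 0 °C should give racemic 2-(1-hydroxyprop-2-yn-1-yl)-3,5-dimethoxy-6-(3-methylbut-2-en-1-yl)phenol F2, used crude.
  - MnO2 in CH2Cl2 should oxidise it to 1-[2-hydroxy-4,6-dimethoxy-3-(3-methylbut-2-en-1-yl)phenyl]prop-2-yn-1-one F3.
  - K2CO3 in acetone should close the pyranone by 6-endo-dig oxa-Michael addition to 5,7-dimethoxy-8-(3-methylbut-2-en-1-yl)-4H-chromen-4-one F4.
  - Asymmetric conjugate addition of PhB(OH)2 with [RhOH(cod)]2 and an electron-poor atropisomeric bisphosphine of the MeO-BIPHEP family (antipode chosen for 2S) should give (2S)-5,7-dimethoxy-8-(3-methylbut-2-en-1-yl)-2-phenylchroman-4-one F5.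
  - NaBH4 in MeOH at 0 °C should give, by axial hydride delivery, (2S,4S)-5,7-dimethoxy-8-(3-methylbut-2-en-1-yl)-2-phenylchroman-4-ol F6 (2,4-cis).
  - Mitsunobu inversion (4-nitrobenzoic acid, PPh3, DIAD, THF) should give (2S,4R)-5,7-dimethoxy-8-(3-methylbut-2-en-1-yl)-2-phenylchroman-4-yl 4-nitrobenzoate F7.
  - K2CO3 in MeOH should release 12.

Step 5.
- What may go wrong: a ruthenium hydride may move the allyl double bond into conjugation with the arene before metathesis, or the hindered environment between O1 and the 7-methoxy group may slow turnover.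
- Fallback, from 10 back to 11: oxidative cleavage (OsO4 cat., NaIO4, 2,6-lutidine, dioxane/H2O) should give 2-[(2S,4R)-5,7-dimethoxy-2-phenyl-4-(triethylsilyloxy)chroman-8-yl]acetaldehyde F8. Wittig olefination with isopropylidenetriphenylphosphorane (from isopropyltriphenylphosphonium iodide and n-BuLi, THF, −78 °C to rt) should then give 11.

Step 2.
- What may go wrong: at 190 °C the ortho-allyl phenol may add across its own alkene to a 2-methyl-2,3-dihydrobenzofuran, or the allyl group may shift to the formyl-bearing ortho carbon with loss of the formyl group.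
- Fallback, from 1 back to 4: electrophilic iodination (N-iodosuccinimide, cat. CF3CO2H, MeCN) at C3, which is ortho to the hydroxyl and para to the 6-methoxy group, should give 2-hydroxy-3-iodo-4,6-dimethoxybenzaldehyde F9. Stille coupling with allyltributylstannane (Pd(PPh3)4, DMF, 90 °C) should then give 4.

Further compounds
F1 | step 4 | 2-hydroxy-4,6-dimethoxy-3-(3-methylbut-2-en-1-yl)benzaldehyde | COc1cc(OC)c(C=O)c(O)c1CC=C(C)C
F2 | step 4 | 2-(1-hydroxyprop-2-yn-1-yl)-3,5-dimethoxy-6-(3-methylbut-2-en-1-yl)phenol (racemic) | COc1cc(OC)c(C(O)C#C)c(O)c1CC=C(C)C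
F3 | step 4 | 1-[2-hydroxy-4,6-dimethoxy-3-(3-methylbut-2-en-1-yl)phenyl]prop-2-yn-1-one | COc1cc(OC)c(C(=O)C#C)c(O)c1CC=C(C)C
F4 | step 4 | 5,7-dimethoxy-8-(3-methylbut-2-en-1-yl)-4H-chromen-4-one | COc1cc(OC)c2c(c1CC=C(C)C)occc2=O
F5 | step 4 | (2S)-5,7-dimethoxy-8-(3-methylbut-2-en-1-yl)-2-phenylchroman-4-one | COc1cc(OC)c2c(c1CC=C(C)C)O[C@H](c1ccccc1)CC2=O
F6 | step 4 | (2S,4S)-5,7-dimethoxy-8-(3-methylbut-2-en-1-yl)-2-phenylchroman-4-ol (2,4-cis) | COc1cc(OC)c2c(c1CC=C(C)C)O[C@H](c1ccccc1)C[C@@H]2O
F7 | step 4 | (2S,4R)-5,7-dimethoxy-8-(3-methylbut-2-en-1-yl)-2-phenylchroman-4-yl 4-nitrobenzoate | COc1cc(OC)c2c(c1CC=C(C)C)O[C@H](c1ccccc1)C[C@H]2OC(=O)c1ccc(cc1)[N+](=O)[O-]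
F8 | step 5 | 2-[(2S,4R)-5,7-dimethoxy-2-phenyl-4-(triethylsilyloxy)chroman-8-yl]acetaldehyde | COc1cc(OC)c2c(c1CC=O)O[C@H](c1ccccc1)C[C@H]2O[Si](CC)(CC)CC
F9 | step 2 | 2-hydroxy-3-iodo-4,6-dimethoxybenzaldehyde | COc1cc(OC)c(C=O)c(O)c1I
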